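**Plan**
1. Retrosynthesis: hydrolysis of the methyl ester and aryl pivalate; C3=C4 from a C4 alcohol; the C2 methyl from a C2–CH2–CHO arm by loss of CO; the pyran ring cut at C4–C3 and O1–C2 into a 5-acyloxy-3-methylsalicylaldehyde and a C20 3-methyl-2-enal; that enal cut at its (Z)-C=C(CO2Me) bond into a C10 aldehyde from (2E,6E)-farnesol and an α-homoprenyl phosphonoacetate.
2. Enabling feature: the C3–C2(CH3) unit of the target is a masked 3-methyl-2-enal. The enal methyl carbon becomes C3, the enal C3 becomes C2, and the enal C2 becomes the C2 methyl once C1 leaves as CO. The arene holds the future C4 (CHO on C4a) and O1 (OH on C8a) on neighbouring ring carbons, so O1 lies six atoms from the enal β-carbon once C4–C3 is made.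
3. Forward: the arene (2 steps) and the side-chain enal (7 steps) are made separately. One aminocatalytic domino step joins them, closing the pyran ring and a temporary lactol ring (C2–CH2–CH(OH)–O–C4). The lactol is unlocked by decarbonylation, the C4 hydroxyl is eliminated to the chromene, and both esters are hydrolysed last.
4. Stereochemistry: C2 from the catalyst-controlled oxa-Michael closure; C4 (temporary) from the lactol constraint; 6E from farnesol; 2Z from the Still–Gennari olefination.

Key step: step 10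

Remark: the (R)-catalyst is assigned by analogy with known domino aldol/oxa-Michael reactions of salicylaldehydes; if the opposite sense is found, the (S)-catalyst is used and nothing else changes.

**Route**

Step 1
Reactants: 1 2-methylbenzene-1,4-diol (methylhydroquinone)
Product: 2 4-hydroxy-3-methylphenyl pivalate
Conditions: PivCl (1.0 equiv), pyridine, CH2Cl2, −20 → 0 °C
Reagents that add atoms: pivaloyl chloride, CC(C)(C)C(=O)Cl
Why: Nucleophilic acyl substitution in which the bulky acyl chloride should take the less hindered, more acidic hydroxyl (the one not flanked by the methyl group) and, with one equivalent, stop at the mono-ester; no stereocentre is formed.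

Step 2
Reactants: 2 4-hydroxy-3-methylphenyl pivalate
Product: 3 3-formyl-4-hydroxy-5-methylphenyl pivalate
Conditions: (CH2O)n, MgCl2, Et3N, MeCN, reflux; aq. HCl work-up
Reagents that add atoms: formaldehyde (used as paraformaldehyde), C=O
Why: Casnati–Skattebøl ortho-formylation, in which the phenoxide ArOMgCl formed from MgCl2 and Et3N delivers formaldehyde to the only free ortho position and a second formaldehyde oxidises the benzylic alkoxide by hydride transfer; the hindered aryl pivalate should survive.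

Step 3
Reactants: 4 methyl 2-[bis(2,2,2-trifluoroethoxy)phosphoryl]acetate; 5 5-bromo-2-methylpent-2-ene
Product: 6 methyl 2-[bis(2,2,2-trifluoroethoxy)phosphoryl]-6-methylhept-5-enoate (racemic)
Conditions: NaH, THF/DMF, 0 °C; then 5, 50 °C
Reagents that add atoms: none
Why: SN2 C-alkylation of the stabilised phosphonoacetate anion by the primary bromide (malonate-type alkylation); the new α-centre is racemic and disappears in step 7.

Step 4
Reactants: 7 (2E,6E)-farnesol
Product: 8 (2E,6E)-farnesyl tert-butyldiphenylsilyl ether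
Conditions: TBDPSCl, imidazole, DMF, 20 °C
Reagents that add atoms: tert-butyl(chloro)diphenylsilane, CC(C)(C)[Si](Cl)(c1ccccc1)c1ccccc1
Why: Imidazole-promoted silylation of the primary allylic alcohol gives an ether that should survive NBS, carbonate, periodic acid and the olefination base.

Step 5
Reactants: 8 (2E,6E)-farnesyl tert-butyldiphenylsilyl ether
Product: 10 tert-butyl{[(2E,6E)-9-(3,3-dimethyloxiran-2-yl)-3,7-dimethylnona-2,6-dien-1-yl]oxy}diphenylsilane (racemic epoxide), via bromohydrin 9 (not isolated)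
Conditions: NBS, THF/H2O, 0 °C; then K2CO3, MeOH, 20 °C
Reagents that add atoms: water, O (epoxide oxygen); N-bromosuccinimide, O=C1CCC(=O)N1Br (its bromine is carried by 9 only)
Why: Terminal-selective bromohydrin formation in aqueous THF (bromonium ion on the most accessible, most electron-rich trisubstituted alkene, water at the tertiary carbon) followed by intramolecular Williamson closure; the epoxide centre is racemic and is destroyed in step 6.

Step 6
Reactants: 10 the racemic terminal epoxide
Product: 12 (4E,8E)-10-[(tert-butyldiphenylsilyl)oxy]-4,8-dimethyldeca-4,8-dienal, via diol 11 (not isolated)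
Conditions: H5IO6, THF/H2O, 0 °C
Reagents that add atoms: water, O (taken up at the tertiary carbon of diol 11; it leaves again in the acetone)
Why: Acid-promoted epoxide hydrolysis and Malaprade glycol cleavage in one pot should excise the terminal C3 unit as acetone and leave the aldehyde, with the silyl ether and the two trisubstituted alkenes untouched.

Step 7
Reactants: 12 (4E,8E)-10-[(tert-butyldiphenylsilyl)oxy]-4,8-dimethyldeca-4,8-dienal; 6 the α-homoprenyl phosphonate
Product: 13 methyl (2Z,6E,10E)-12-[(tert-butyldiphenylsilyl)oxy]-6,10-dimethyl-2-(4-methylpent-3-en-1-yl)dodeca-2,6,10-trienoate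
Conditions: 6, KN(SiMe3)2, 18-crown-6, THF, −78 °C; then 12, −78 °C
Reagents that add atoms: none
Why: Still–Gennari variant of the Horner–Wadsworth–Emmons olefination, in which the electron-poor bis(trifluoroethyl) phosphonate and a dissociated potassium counter-ion make elimination from the kinetic adduct fast, which should give the (Z)-trisubstituted enoate (ester cis to the new chain CH2).

Step 8
Reactants: 13 the silyl-protected (Z)-enoate
Product: 14 methyl (2Z,6E,10E)-12-hydroxy-6,10-dimethyl-2-(4-methylpent-3-en-1-yl)dodeca-2,6,10-trienoate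
Conditions: Bu4NF, THF, 0 → 20 °C
Reagents that add atoms: none
Why: Fluoride-induced cleavage of the silyl ether (strong Si–F bond) should free the allylic alcohol without touching the ester or the alkene geometries.

Step 9
Reactants: 14 the allylic alcohol
Product: 15 methyl (2Z,6E,10E)-6,10-dimethyl-2-(4-methylpent-3-en-1-yl)-12-oxododeca-2,6,10-trienoate
Conditions: MnO2, CH2Cl2, 20 °C
Reagents that add atoms: none
Why: MnO2 oxidises only the allylic alcohol to the enal under neutral conditions and should leave the isolated alkenes and the enoate alone.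

Step 10
Reactants: 3 3-formyl-4-hydroxy-5-methylphenyl pivalate; 15 the C20 enal
Product: 18 bridged lactol (chroman numbering: C2 R carries the side chain; a CH2–CH(OH)–O bridge runs from C2 to C4 R; lactol carbon as both epimers; 2,6-methano-1,5-benzodioxocin-4-ol skeleton), via vinylogous aldol adduct 16 (not isolated), via hydroxy aldehyde 17 (not isolated)
Conditions: (R)-2-{bis[3,5-bis(trifluoromethyl)phenyl][(trimethylsilyl)oxy]methyl}pyrrolidine (30 mol %), PhCO2H (30 mol %), toluene, 20 °C
Reagents that add atoms: none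
Why: The catalyst and 15 form an iminium ion whose C3 methyl group is deprotonated to a 1-aminodiene; its terminal CH2 adds to the aldehyde carbon of 3 (vinylogous aldol addition, C4–C3 bond) to give iminium ion 16, the phenol oxygen closes the pyran ring on the iminium β-carbon (oxa-Michael addition, 6-exo-trig, O1–C2 bond), and after hydrolysis to 17 the C4 hydroxyl closes the temporary lactol ring (hemiacetal formation, 6-exo-trig). The closest known reaction type is the aminocatalytic domino aldol/oxa-Michael reaction of salicylaldehydes with 3-methyl-substituted 2-enals under diarylprolinol silyl ether catalysis. C2 is set in the oxa-Michael step: by analogy with that reaction, the (R)-catalyst should give the C2 arrangement of the (R)-target. C4 is set by the ring system, since only the isomer with the C4 hydroxyl cis to the CH2CHO arm can form the lactol bridge, while the aldol and oxa-Michael steps are reversible and feed this sink; the lactol carbon is not controlled and does not matter. The step needs regioselectivity for the methyl-derived CH2 over C4 and Cα of the dienamine, which the unhindered terminus and the lactol sink should secure, and chemoselectivity over the (Z)-enoate, which cannot form an iminium ion.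

Step 11
Reactants: 18 the bridged lactol
Product: 19 methyl (2Z,6E)-9-[(2R,4R)-4-hydroxy-2,8-dimethyl-6-(pivaloyloxy)chroman-2-yl]-6-methyl-2-(4-methylpent-3-en-1-yl)nona-2,6-dienoate
Conditions: RhCl(PPh3)3 (1.1 equiv), toluene, 100 °C, argon
Reagents that add atoms: none
Why: Tsuji–Wilkinson decarbonylation, in which lactol 18, the ring tautomer of hydroxy aldehyde 17, should react through the small equilibrium share of that open form present at 100 °C (aldehyde C–H oxidative addition, CO extrusion, C–H reductive elimination from the 18-electron complex RhCl(H)(R)(CO)(PPh3)2 of trivalent rhodium, which has no free site for β-aryloxy elimination), so that the CH2–CHO arm becomes the C2 methyl group with C2 and C4 untouched.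

Step 12
Reactants: 19 the (2R,4R)-chroman-4-ol
Product: 20 methyl (2Z,6E)-9-[(2R)-2,8-dimethyl-6-(pivaloyloxy)-2H-chromen-2-yl]-6-methyl-2-(4-methylpent-3-en-1-yl)nona-2,6-dienoate
Conditions: Burgess reagent (methyl N-(triethylammoniosulfonyl)carbamate), toluene, 50 °C
Reagents that add atoms: none
Why: Burgess dehydration, in which the C4 sulfamate ester collapses by syn-elimination with a C3 hydrogen (the only β-hydrogens), should give the C3=C4 alkene under non-acidic conditions; the C4 stereocentre is removed and C2 is not involved.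

Step 13
Reactants: 20 the chromene diester
Product: 21 (R)-sargachromenol
Conditions: LiOH, THF/MeOH/H2O (degassed), 40 °C, dark; then aq. HCl to pH 4, 0 °C
Reagents that add atoms: lithium hydroxide, [Li+].[OH-] (its oxygen becomes the hydroxyl oxygen of the carboxylic acid)
Why: Saponification (acyl–oxygen cleavage) removes the methyl ester and the aryl pivalate in one operation, and exclusion of air and light should protect the electron-rich phenolate and the 2H-chromene so that C2 and the alkene geometries stay as set.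

**Compound list**

1 | 2-methylbenzene-1,4-diol | Cc1cc(O)ccc1O | starting material
2 | 4-hydroxy-3-methylphenyl pivalate | Cc1cc(OC(=O)C(C)(C)C)ccc1O | intermediate
3 | 3-formyl-4-hydroxy-5-methylphenyl pivalate | CC(C)(C)C(=O)Oc1cc(C)c(O)c(C=O)c1 | intermediate
4 | methyl 2-[bis(2,2,2-trifluoroethoxy)phosphoryl]acetate | COC(=O)CP(=O)(OCC(F)(F)F)OCC(F)(F)F | starting material
5 | 5-bromo-2-methylpent-2-ene | CC(C)=CCCBr | starting material
6 | methyl 2-[bis(2,2,2-trifluoroethoxy)phosphoryl]-6-methylhept-5-enoate (racemic) | COC(=O)C(CCC=C(C)C)P(=O)(OCC(F)(F)F)OCC(F)(F)F | intermediate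
7 | (2E,6E)-farnesol | CC(C)=CCC/C(C)=C/CC/C(C)=C/CO | starting material
8 | (2E,6E)-farnesyl tert-butyldiphenylsilyl ether | CC(C)=CCC/C(C)=C/CC/C(C)=C/CO[Si](c1ccccc1)(c1ccccc1)C(C)(C)C | intermediate
9 | tert-butyl{[(2E,6E)-10-bromo-11-hydroxy-3,7,11-trimethyldodeca-2,6-dien-1-yl]oxy}diphenylsilane (racemic) | CC(C)(O)C(Br)CC/C(C)=C/CC/C(C)=C/CO[Si](c1ccccc1)(c1ccccc1)C(C)(C)C | intermediate (not isolated)
10 | tert-butyl{[(2E,6E)-9-(3,3-dimethyloxiran-2-yl)-3,7-dimethylnona-2,6-dien-1-yl]oxy}diphenylsilane (racemic) | CC1(C)OC1CC/C(C)=C/CC/C(C)=C/CO[Si](c1ccccc1)(c1ccccc1)C(C)(C)C | intermediate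
11 | (6E,10E)-12-[(tert-butyldiphenylsilyl)oxy]-2,6,10-trimethyldodeca-6,10-diene-2,3-diol (racemic) | CC(C)(O)C(O)CC/C(C)=C/CC/C(C)=C/CO[Si](c1ccccc1)(c1ccccc1)C(C)(C)C | intermediate (not isolated)
12 | (4E,8E)-10-[(tert-butyldiphenylsilyl)oxy]-4,8-dimethyldeca-4,8-dienal | O=CCC/C(C)=C/CC/C(C)=C/CO[Si](c1ccccc1)(c1ccccc1)C(C)(C)C | intermediate
13 | methyl (2Z,6E,10E)-12-[(tert-butyldiphenylsilyl)oxy]-6,10-dimethyl-2-(4-methylpent-3-en-1-yl)dodeca-2,6,10-trienoate | CC(C)=CCC/C(=C/CC/C(C)=C/CC/C(C)=C/CO[Si](c1ccccc1)(c1ccccc1)C(C)(C)C)C(=O)OC | intermediate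
14 | methyl (2Z,6E,10E)-12-hydroxy-6,10-dimethyl-2-(4-methylpent-3-en-1-yl)dodeca-2,6,10-trienoate | CC(C)=CCC/C(=C/CC/C(C)=C/CC/C(C)=C/CO)C(=O)OC | intermediate
15 | methyl (2Z,6E,10E)-6,10-dimethyl-2-(4-methylpent-3-en-1-yl)-12-oxododeca-2,6,10-trienoate | CC(C)=CCC/C(=C/CC/C(C)=C/CC/C(C)=C/C=O)C(=O)OC | intermediate
16 | vinylogous aldol adduct: methyl (2Z,6E)-12-hydroxy-12-[2-hydroxy-3-methyl-5-(pivaloyloxy)phenyl]-6-methyl-2-(4-methylpent-3-en-1-yl)-10-(2-oxoethylidene)dodeca-2,6-dienoate (drawn as the free aldehyde; in the flask it is the iminium ion of the catalyst; carbinol centre and enal geometry not fixed) | CC(C)=CCC/C(=C/CC/C(C)=C/CCC(CC(O)c1cc(OC(=O)C(C)(C)C)cc(C)c1O)=CC=O)C(=O)OC | intermediate (not isolated)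
17 | hydroxy aldehyde: methyl (2Z,6E)-9-[(2R,4R)-4-hydroxy-8-methyl-2-(2-oxoethyl)-6-(pivaloyloxy)chroman-2-yl]-6-methyl-2-(4-methylpent-3-en-1-yl)nona-2,6-dienoate (open form of 18) | CC(C)=CCC/C(=C/CC/C(C)=C/CC[C@]1(CC=O)C[C@@H](O)c2cc(OC(=O)C(C)(C)C)cc(C)c2O1)C(=O)OC | intermediate (not isolated)
18 | bridged lactol: chroman C2 (R) carries the nonadienoate side chain; CH2–CH(OH)–O bridge from C2 to C4 (R); 8-methyl; 6-pivaloyloxy; lactol carbon as both epimers | CC(C)=CCC/C(=C/CC/C(C)=C/CC[C@]1(CC(O)O2)C[C@@H]2c3cc(OC(=O)C(C)(C)C)cc(C)c3O1)C(=O)OC | intermediate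
19 | methyl (2Z,6E)-9-[(2R,4R)-4-hydroxy-2,8-dimethyl-6-(pivaloyloxy)chroman-2-yl]-6-methyl-2-(4-methylpent-3-en-1-yl)nona-2,6-dienoate | CC(C)=CCC/C(=C/CC/C(C)=C/CC[C@]1(C)C[C@@H](O)c2cc(OC(=O)C(C)(C)C)cc(C)c2O1)C(=O)OC | intermediate
20 | methyl (2Z,6E)-9-[(2R)-2,8-dimethyl-6-(pivaloyloxy)-2H-chromen-2-yl]-6-methyl-2-(4-methylpent-3-en-1-yl)nona-2,6-dienoate | CC(C)=CCC/C(=C/CC/C(C)=C/CC[C@]1(C)C=Cc2cc(OC(=O)C(C)(C)C)cc(C)c2O1)C(=O)OC | intermediate
21 | (R)-sargachromenol, (2Z,6E)-9-[(2R)-6-hydroxy-2,8-dimethyl-2H-chromen-2-yl]-6-methyl-2-(4-methylpent-3-en-1-yl)nona-2,6-dienoic acid | CC(C)=CCC/C(=C/CC/C(C)=C/CC[C@]1(C)C=Cc2cc(O)cc(C)c2O1)C(=O)O | target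

**Count and risks**

Total step count: 13. Longest linear sequence: 10 steps (steps 4–13, from farnesol).

Steps most likely to fail:

1. Step 10. The dienamine may form the C–C bond through the wrong carbon, the cascade may stall before ring closure, or the oxa-Michael closure may show poor (or opposite) facial discrimination. The fallback sets out from 3 and 15 and returns at 20. The two are condensed with K2CO3 in dioxane at reflux (base-mediated oxa-Michael addition and intramolecular aldol condensation through the enal α-carbon). This makes the same two ring bonds without a catalyst-controlled step and should give racemic methyl (2Z,6E)-9-[3-formyl-2,8-dimethyl-6-(pivaloyloxy)-2H-chromen-2-yl]-6-methyl-2-(4-methylpent-3-en-1-yl)nona-2,6-dienoate F1. Tsuji–Wilkinson decarbonylation of its vinylic formyl group (RhCl(PPh3)3, toluene, 110 °C) should give racemic methyl (2Z,6E)-9-[2,8-dimethyl-6-(pivaloyloxy)-2H-chromen-2-yl]-6-methyl-2-(4-methylpent-3-en-1-yl)nona-2,6-dienoate F2. Preparative HPLC on an amylose tris(3,5-dimethylphenylcarbamate) phase should then deliver 20.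

2. Step 11. The bridged lactol may open too slowly, so that forcing temperatures are needed, at which retro-oxa-Michael ring opening of the open form 17 and re-closure would erode the C2 configuration. The fallback sets out from 18 and returns at 20; it dismantles the lactol first so that the carbon is excised from a free aldehyde near ambient temperature. NaBH4 (THF/MeOH, 0 °C) should reduce 18 to methyl (2Z,6E)-9-[(2S,4R)-4-hydroxy-2-(2-hydroxyethyl)-8-methyl-6-(pivaloyloxy)chroman-2-yl]-6-methyl-2-(4-methylpent-3-en-1-yl)nona-2,6-dienoate F3, in which C2 is arranged in space as in 18 and only the descriptor changes with substituent ranking. TBSCl and imidazole (CH2Cl2, 0 °C) should silylate only the primary hydroxyl to methyl (2Z,6E)-9-[(2S,4R)-2-{2-[(tert-butyldimethylsilyl)oxy]ethyl}-4-hydroxy-8-methyl-6-(pivaloyloxy)chroman-2-yl]-6-methyl-2-(4-methylpent-3-en-1-yl)nona-2,6-dienoate F4. Burgess reagent (toluene, 50 °C) should then give methyl (2Z,6E)-9-[(2S)-2-{2-[(tert-butyldimethylsilyl)oxy]ethyl}-8-methyl-6-(pivaloyloxy)-2H-chromen-2-yl]-6-methyl-2-(4-methylpent-3-en-1-yl)nona-2,6-dienoate F5. HF·pyridine (THF/pyridine, 0 °C) should free the primary alcohol as methyl (2Z,6E)-9-[(2S)-2-(2-hydroxyethyl)-8-methyl-6-(pivaloyloxy)-2H-chromen-2-yl]-6-methyl-2-(4-methylpent-3-en-1-yl)nona-2,6-dienoate F6. Dess–Martin periodinane with NaHCO3 (CH2Cl2, 0 °C) should give methyl (2Z,6E)-9-[(2S)-8-methyl-2-(2-oxoethyl)-6-(pivaloyloxy)-2H-chromen-2-yl]-6-methyl-2-(4-methylpent-3-en-1-yl)nona-2,6-dienoate F7. RhCl(PPh3)3 (toluene, 25–40 °C) should decarbonylate this unhindered, lactol-free aldehyde to 20.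

3. Step 12. Ionisation at C4 may be followed by capture of the benzylic cation by the nearby side-chain alkene (cation–olefin cyclisation) in place of proton loss. The fallback sets out from 19 and returns at 20; it never generates a C4 cation. Dess–Martin periodinane (CH2Cl2, 20 °C) should oxidise 19 to methyl (2Z,6E)-9-[(2R)-2,8-dimethyl-4-oxo-6-(pivaloyloxy)chroman-2-yl]-6-methyl-2-(4-methylpent-3-en-1-yl)nona-2,6-dienoate F8. LiN(SiMe3)2 then PhNTf2 (THF, −78 °C, kept cold to avoid ring opening of the enolate) should give methyl (2Z,6E)-9-[(2R)-2,8-dimethyl-6-(pivaloyloxy)-4-{[(trifluoromethyl)sulfonyl]oxy}-2H-chromen-2-yl]-6-methyl-2-(4-methylpent-3-en-1-yl)nona-2,6-dienoate F9. Palladium-catalysed formate reduction of the enol triflate (Pd(OAc)2, PPh3, Bu3N, HCO2H, DMF, 60 °C) should give 20.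

**Further compounds**

F1 | step 10 | racemic methyl (2Z,6E)-9-[3-formyl-2,8-dimethyl-6-(pivaloyloxy)-2H-chromen-2-yl]-6-methyl-2-(4-methylpent-3-en-1-yl)nona-2,6-dienoate | CC(C)=CCC/C(=C/CC/C(C)=C/CCC1(C)Oc2c(C)cc(OC(=O)C(C)(C)C)cc2C=C1C=O)C(=O)OC
F2 | step 10 | racemic methyl (2Z,6E)-9-[2,8-dimethyl-6-(pivaloyloxy)-2H-chromen-2-yl]-6-methyl-2-(4-methylpent-3-en-1-yl)nona-2,6-dienoate | CC(C)=CCC/C(=C/CC/C(C)=C/CCC1(C)C=Cc2cc(OC(=O)C(C)(C)C)cc(C)c2O1)C(=O)OC
F3 | step 11 | methyl (2Z,6E)-9-[(2S,4R)-4-hydroxy-2-(2-hydroxyethyl)-8-methyl-6-(pivaloyloxy)chroman-2-yl]-6-methyl-2-(4-methylpent-3-en-1-yl)nona-2,6-dienoate | CC(C)=CCC/C(=C/CC/C(C)=C/CC[C@]1(CCO)C[C@@H](O)c2cc(OC(=O)C(C)(C)C)cc(C)c2O1)C(=O)OC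
F4 | step 11 | methyl (2Z,6E)-9-[(2S,4R)-2-{2-[(tert-butyldimethylsilyl)oxy]ethyl}-4-hydroxy-8-methyl-6-(pivaloyloxy)chroman-2-yl]-6-methyl-2-(4-methylpent-3-en-1-yl)nona-2,6-dienoate | CC(C)=CCC/C(=C/CC/C(C)=C/CC[C@]1(CCO[Si](C)(C)C(C)(C)C)C[C@@H](O)c2cc(OC(=O)C(C)(C)C)cc(C)c2O1)C(=O)OC
F5 | step 11 | methyl (2Z,6E)-9-[(2S)-2-{2-[(tert-butyldimethylsilyl)oxy]ethyl}-8-methyl-6-(pivaloyloxy)-2H-chromen-2-yl]-6-methyl-2-(4-methylpent-3-en-1-yl)nona-2,6-dienoate | CC(C)=CCC/C(=C/CC/C(C)=C/CC[C@]1(CCO[Si](C)(C)C(C)(C)C)C=Cc2cc(OC(=O)C(C)(C)C)cc(C)c2O1)C(=O)OC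
F6 | step 11 | methyl (2Z,6E)-9-[(2S)-2-(2-hydroxyethyl)-8-methyl-6-(pivaloyloxy)-2H-chromen-2-yl]-6-methyl-2-(4-methylpent-3-en-1-yl)nona-2,6-dienoate | CC(C)=CCC/C(=C/CC/C(C)=C/CC[C@]1(CCO)C=Cc2cc(OC(=O)C(C)(C)C)cc(C)c2O1)C(=O)OC
F7 | step 11 | methyl (2Z,6E)-9-[(2S)-8-methyl-2-(2-oxoethyl)-6-(pivaloyloxy)-2H-chromen-2-yl]-6-methyl-2-(4-methylpent-3-en-1-yl)nona-2,6-dienoate | CC(C)=CCC/C(=C/CC/C(C)=C/CC[C@]1(CC=O)C=Cc2cc(OC(=O)C(C)(C)C)cc(C)c2O1)C(=O)OC
F8 | step 12 | methyl (2Z,6E)-9-[(2R)-2,8-dimethyl-4-oxo-6-(pivaloyloxy)chroman-2-yl]-6-methyl-2-(4-methylpent-3-en-1-yl)nona-2,6-dienoate | CC(C)=CCC/C(=C/CC/C(C)=C/CC[C@]1(C)CC(=O)c2cc(OC(=O)C(C)(C)C)cc(C)c2O1)C(=O)OC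
F9 | step 12 | methyl (2Z,6E)-9-[(2R)-2,8-dimethyl-6-(pivaloyloxy)-4-{[(trifluoromethyl)sulfonyl]oxy}-2H-chromen-2-yl]-6-methyl-2-(4-methylpent-3-en-1-yl)nona-2,6-dienoate | CC(C)=CCC/C(=C/CC/C(C)=C/CC[C@]1(C)C=C(OS(=O)(=O)C(F)(F)F)c2cc(OC(=O)C(C)(C)C)cc(C)c2O1)C(=O)OC
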